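**Strategy.** The upper pyran ring (O1–C2–C3–C4–C4a–C8a, ring C) is a chroman. It is cut by a retro-[4+2] into an ortho-quinone methide on ring A, whose exocyclic C4 already carries the finished lower flavanoid, and an (E)-2-arylvinyl acetate that brings C2, C3 and ring B. One acid-catalysed asymmetric oxa-Diels–Alder reaction joins the two advanced fragments, closes the last ring by forming C3–C4 and O1–C2, and sets C2, C3 and C4 in the all-trans array that the E alkene and an aryl-endo approach dictate. The precursor is an ortho-hydroxybenzhydrol on C6 of a benzyl-protected (2R,3R)-dihydroflavonol; its C4 ketone, inert to acid, is reduced last to the 3,4-trans diol.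

Key step: step 11

Assumption: the sense of induction of the binaphthyl catalyst in step 11 cannot be assigned with certainty in advance; the enantiomer to be used is chosen once a first run shows which face of C4 is preferred.
Assumption: compounds 1, 4 and 10, bis[(pinacolato)boryl]methane and both catalyst enantiomers are taken as commercial.

**Step 1**
Reactants: 1 1-[4-(benzyloxy)-2-hydroxyphenyl]ethanone
Product: 2 1-[4-(benzyloxy)-5-bromo-2-hydroxyphenyl]ethanone
Conditions: NBS, MeCN, 0 °C to rt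
Reagents that add atoms: N-bromosuccinimide O=C1CCC(=O)N1Br
Why: Electrophilic aromatic bromination should go to C5, which is para to the free phenol and ortho to the benzyloxy group and is less hindered than C3 between the two oxygens.

**Step 2**
Reactants: 2 1-[4-(benzyloxy)-5-bromo-2-hydroxyphenyl]ethanone
Product: 3 1-[4-(benzyloxy)-5-bromo-2-(methoxymethoxy)phenyl]ethanone
Conditions: MOMCl, iPr2NEt, CH2Cl2, 0 to 40 °C
Reagents that add atoms: chloromethyl methyl ether COCCl
Why: Williamson-type O-alkylation masks the chelated phenol as an acetal that survives the basic steps 3 and 4 and is released by the acid of step 5.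

**Step 3**
Reactants: 3 1-[4-(benzyloxy)-5-bromo-2-(methoxymethoxy)phenyl]ethanone; 4 3,4-bis(benzyloxy)benzaldehyde
Product: 5 (E)-1-[4-(benzyloxy)-5-bromo-2-(methoxymethoxy)phenyl]-3-[3,4-bis(benzyloxy)phenyl]prop-2-en-1-one
Conditions: KOH, EtOH/THF, rt
Reagents that add atoms: none
Why: Claisen–Schmidt aldol condensation of the methyl ketone with the non-enolisable aldehyde gives the E enone after E1cB dehydration.

**Step 4**
Reactants: 5 the (E)-chalcone
Product: 6 [4-(benzyloxy)-5-bromo-2-(methoxymethoxy)phenyl][(2R,3S)-3-[3,4-bis(benzyloxy)phenyl]oxiran-2-yl]methanone (trans epoxide)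
Conditions: poly-L-leucine, urea–H2O2, DBU, THF, rt
Reagents that add atoms: hydrogen peroxide (used as its urea adduct) OO
Why: Juliá–Colonna epoxidation, a Weitz–Scheffer conjugate addition of hydroperoxide inside the helical peptide, should give the trans (2R,3S) epoxy ketone, the face being set by the L-configured polypeptide.

**Step 5**
Reactants: 6 the (2R,3S)-epoxy ketone
Product: 8 (2R,3R)-7-(benzyloxy)-2-[3,4-bis(benzyloxy)phenyl]-6-bromo-3-hydroxy-2,3-dihydro-4H-chromen-4-one, via 2-hydroxyphenyl epoxy ketone 7 (not isolated)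
Conditions: conc. HCl, MeOH/THF, 55 °C
Reagents that add atoms: none
Why: Acid removes the methoxymethyl group and the freed phenol opens the protonated epoxide at the benzylic carbon (6-endo, SN2-like, inversion), which turns the trans epoxide into the 2,3-trans (2R,3R) dihydroflavonol while the epoxide carbon next to the ketone keeps its configuration as C3.

**Step 6**
Reactants: 8 the 6-bromo-dihydroflavonol
Product: 9 (2R,3R)-7-(benzyloxy)-2-[3,4-bis(benzyloxy)phenyl]-3-hydroxy-4-oxo-3,4-dihydro-2H-chromene-6-carbaldehyde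
Conditions: Pd(OAc)2 (2 mol %), di(1-adamantyl)-n-butylphosphine, TMEDA, CO/H2 (1:1, 5 bar), toluene, 100 °C
Reagents that add atoms: carbon monoxide [C-]#[O+]
Why: Palladium-catalysed reductive carbonylation (oxidative addition of the aryl bromide to zerovalent palladium, CO insertion, hydrogenolysis of the acyl palladium species) should give the aldehyde without touching the ketone, the carbinol or the benzyl ethers.

**Step 7**
Reactants: 9 the 6-carbaldehyde; 10 3-hydroxyphenyl benzoate
Product: 12 4-{[(2R,3R)-7-(benzyloxy)-2-[3,4-bis(benzyloxy)phenyl]-3-hydroxy-4-oxo-3,4-dihydro-2H-chromen-6-yl](hydroxy)methyl}-3-hydroxyphenyl benzoate (both carbinol epimers), via bromomagnesium phenoxide 11 (not isolated)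
Conditions: 10, EtMgBr, Et2O, 0 °C; then toluene, 9, rt; aq NH4Cl
Reagents that add atoms: none
Why: Magnesium phenoxide-mediated ortho-specific hydroxyalkylation delivers the magnesium-bound aldehyde through a six-membered chelate to the phenoxide carbon ortho to oxygen and para to the benzoyloxy group, the hindered aryl ketone stays untouched, and the new carbinol centre needs no control because it becomes trigonal in step 11.

**Step 8**
Reactants: 4 3,4-bis(benzyloxy)benzaldehyde
Product: 13 2-[(E)-2-[3,4-bis(benzyloxy)phenyl]ethenyl]-4,4,5,5-tetramethyl-1,3,2-dioxaborolane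
Conditions: CH2(Bpin)2, LiTMP (from 2,2,6,6-tetramethylpiperidine and n-BuLi), THF, −78 °C to rt
Reagents that add atoms: bis[(pinacolato)boryl]methane CC1(C)OB(CB2OC(C)(C)C(C)(C)O2)OC1(C)C
Why: Boron–Wittig olefination: the lithiated geminal diboronate adds to the aldehyde and syn-elimination of the boron–oxygen pair gives the E-alkenyl boronate.

**Step 9**
Reactants: 13 the (E)-alkenyl pinacol boronate
Product: 14 potassium (E)-{2-[3,4-bis(benzyloxy)phenyl]ethenyl}trifluoroborate
Conditions: KHF2, MeOH/H2O, rt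
Reagents that add atoms: potassium hydrogen difluoride [K+].F[H-]F
Why: Fluoride exchange at boron converts the pinacol ester into the crystalline trifluoroborate with the alkene geometry unchanged.

**Step 10**
Reactants: 14 the potassium (E)-alkenyltrifluoroborate
Product: 15 (E)-2-[3,4-bis(benzyloxy)phenyl]ethenyl acetate
Conditions: AcOH, CuBr (10 mol %), DMAP, 4 Å MS, O2 (1 atm), MeCN, 60 °C
Reagents that add atoms: acetic acid CC(=O)O
Why: Chan–Lam-type oxidative copper-catalysed C–O coupling of the alkenyl trifluoroborate with the carboxylic acid is stereoretentive and should give the E enol acetate.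

**Step 11**
Reactants: 12 the ortho-hydroxybenzhydrol; 15 the (E)-enol acetate
Product: 17 (2R,3S,4S)-3-acetoxy-2-[3,4-bis(benzyloxy)phenyl]-4-[(2R,3R)-7-(benzyloxy)-2-[3,4-bis(benzyloxy)phenyl]-3-hydroxy-4-oxo-3,4-dihydro-2H-chromen-6-yl]-3,4-dihydro-2H-chromen-7-yl benzoate (upper ring 2,3-trans-3,4-trans), via ortho-quinone methide 16 (not isolated)
Conditions: 3,3′-bis(2,4,6-triisopropylphenyl)-1,1′-binaphthyl-2,2′-diyl N-triflylphosphoramide (10 mol %, whichever enantiomer leads to 17), 15 (3 equiv), CHCl3, 4 Å MS, 0 °C to rt, slow addition of 12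
Reagents that add atoms: none
Why: Proposed new method: the chiral acid ionises the carbinol of 12 to the (E)-ortho-quinone methide 16, held as a hydrogen-bonded ion pair, and the alkene of 15 adds across C4=C4a–C8a=O in an asynchronous inverse-electron-demand oxa-[4+2] cycloaddition, the closest known reaction type being the chiral phosphoric acid or N-triflylphosphoramide catalysed cycloaddition of ortho-hydroxybenzhydrol-derived quinone methides with styrenes, to which the β-acyloxy group is the untested addition. Ring C closes in a [4+2] hetero-Diels–Alder mode, C3–C4 forming ahead of O1–C2. The regiochemistry needed (C4 to the acetoxy-bearing carbon, O1 to the benzylic carbon) is secured by the 4-benzyloxyphenyl group, which stabilises the developing positive charge far better than an acyloxy oxygen can. C2 and C3 are trans because the E geometry of 15 is transferred suprafacially, C3 and C4 are trans (C2-aryl and C4-aryl cis) through the (E)-quinone methide and the aryl-endo transition state, and the absolute configuration of all three centres follows from the face of C4 that the chiral phosphoramide anion leaves open, the stereocentres of the lower unit being too remote to compete. The benzoate on the ring A oxygen makes 16 more electrophilic and ring A less nucleophilic, so that cycloaddition with excess 15 should outpace Friedel–Crafts self-condensation, and the lower C4 ketone keeps the lower heterocycle inert to the acid.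

**Step 12**
Reactants: 17 the cycloadduct
Product: 18 (2R,3R)-7-(benzyloxy)-2-[3,4-bis(benzyloxy)phenyl]-6-[(2R,3S,4S)-2-[3,4-bis(benzyloxy)phenyl]-3,7-dihydroxy-3,4-dihydro-2H-chromen-4-yl]-3-hydroxy-2,3-dihydro-4H-chromen-4-one
Conditions: K2CO3, MeOH/THF, 0 °C to rt
Reagents that add atoms: none
Why: Base-catalysed transesterification (Zemplén-type methanolysis) cleaves the aryl benzoate and the secondary acetate without touching a stereocentre, the 2,3-trans dihydroflavonol being the thermodynamic isomer at its enolisable C3.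

**Step 13**
Reactants: 18 the penta-O-benzyl ketone
Product: 19 (2R,3R)-2-(3,4-dihydroxyphenyl)-6-[(2R,3S,4R)-2-(3,4-dihydroxyphenyl)-3,7-dihydroxy-3,4-dihydro-2H-chromen-4-yl]-3,7-dihydroxy-2,3-dihydro-4H-chromen-4-one
Conditions: H2 (1 atm), Pd(OH)2/C, THF/MeOH, rt
Reagents that add atoms: none
Why: Hydrogenolysis removes the five benzyl ethers while the deactivated C4 ketone is kept on purpose, since a free C4 carbinol would itself be open to hydrogenolysis.

**Step 14**
Reactants: 19 the free phenolic ketone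
Product: 20 CNP0280090.3, (2R,3S,4R)-2-(3,4-dihydroxyphenyl)-6-[(2R,3S,4R)-2-(3,4-dihydroxyphenyl)-3,7-dihydroxy-3,4-dihydro-2H-chromen-4-yl]-3,4-dihydro-2H-chromene-3,4,7-triol
Conditions: NaBH4, EtOH, 0 °C to rt; AcOH to pH 6
Reagents that add atoms: none
Why: Hydride reduction of the 2,3-trans dihydroflavonol carbonyl should give the 2,3-trans-3,4-trans diol (new lower C4, R) by axial hydride delivery anti-periplanar to the axial C3–H, the usual substrate-controlled outcome for trans-dihydroflavonols.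

**Compound list**

1 | 1-[4-(benzyloxy)-2-hydroxyphenyl]ethanone | CC(=O)c1ccc(OCc2ccccc2)cc1O | starting material
2 | 1-[4-(benzyloxy)-5-bromo-2-hydroxyphenyl]ethanone | CC(=O)c1cc(Br)c(OCc2ccccc2)cc1O | intermediate
3 | 1-[4-(benzyloxy)-5-bromo-2-(methoxymethoxy)phenyl]ethanone | CC(=O)c1cc(Br)c(OCc2ccccc2)cc1OCOC | intermediate
4 | 3,4-bis(benzyloxy)benzaldehyde | O=Cc1ccc(OCc2ccccc2)c(OCc2ccccc2)c1 | starting material
5 | (E)-1-[4-(benzyloxy)-5-bromo-2-(methoxymethoxy)phenyl]-3-[3,4-bis(benzyloxy)phenyl]prop-2-en-1-one | COCOc1cc(OCc2ccccc2)c(Br)cc1C(=O)/C=C/c1ccc(OCc2ccccc2)c(OCc2ccccc2)c1 | intermediate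
6 | [4-(benzyloxy)-5-bromo-2-(methoxymethoxy)phenyl][(2R,3S)-3-[3,4-bis(benzyloxy)phenyl]oxiran-2-yl]methanone | COCOc1cc(OCc2ccccc2)c(Br)cc1C(=O)[C@@H]1O[C@H]1c1ccc(OCc2ccccc2)c(OCc2ccccc2)c1 | intermediate
7 | [4-(benzyloxy)-5-bromo-2-hydroxyphenyl][(2R,3S)-3-[3,4-bis(benzyloxy)phenyl]oxiran-2-yl]methanone (not isolated) | Oc1cc(OCc2ccccc2)c(Br)cc1C(=O)[C@@H]1O[C@H]1c1ccc(OCc2ccccc2)c(OCc2ccccc2)c1 | intermediate
8 | (2R,3R)-7-(benzyloxy)-2-[3,4-bis(benzyloxy)phenyl]-6-bromo-3-hydroxy-2,3-dihydro-4H-chromen-4-one | Brc1cc2c(cc1OCc1ccccc1)O[C@H](c1ccc(OCc3ccccc3)c(OCc3ccccc3)c1)[C@@H](O)C2=O | intermediate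
9 | (2R,3R)-7-(benzyloxy)-2-[3,4-bis(benzyloxy)phenyl]-3-hydroxy-4-oxo-3,4-dihydro-2H-chromene-6-carbaldehyde | O=Cc1cc2c(cc1OCc1ccccc1)O[C@H](c1ccc(OCc3ccccc3)c(OCc3ccccc3)c1)[C@@H](O)C2=O | intermediate
10 | 3-hydroxyphenyl benzoate | O=C(Oc1cccc(O)c1)c1ccccc1 | starting material
11 | bromomagnesium 3-(benzoyloxy)phenoxide (not isolated) | Br[Mg]Oc1cccc(OC(=O)c2ccccc2)c1 | intermediate
12 | 4-{[(2R,3R)-7-(benzyloxy)-2-[3,4-bis(benzyloxy)phenyl]-3-hydroxy-4-oxo-3,4-dihydro-2H-chromen-6-yl](hydroxy)methyl}-3-hydroxyphenyl benzoate, carbinol centre as both epimers | OC(c1ccc(OC(=O)c2ccccc2)cc1O)c1cc2c(cc1OCc1ccccc1)O[C@H](c1ccc(OCc3ccccc3)c(OCc3ccccc3)c1)[C@@H](O)C2=O | intermediate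
13 | 2-[(E)-2-[3,4-bis(benzyloxy)phenyl]ethenyl]-4,4,5,5-tetramethyl-1,3,2-dioxaborolane | CC1(C)OB(/C=C/c2ccc(OCc3ccccc3)c(OCc3ccccc3)c2)OC1(C)C | intermediate
14 | potassium (E)-{2-[3,4-bis(benzyloxy)phenyl]ethenyl}trifluoroborate | [K+].F[B-](F)(F)/C=C/c1ccc(OCc2ccccc2)c(OCc2ccccc2)c1 | intermediate
15 | (E)-2-[3,4-bis(benzyloxy)phenyl]ethenyl acetate | CC(=O)O/C=C/c1ccc(OCc2ccccc2)c(OCc2ccccc2)c1 | intermediate
16 | 4-{(E)-[(2R,3R)-7-(benzyloxy)-2-[3,4-bis(benzyloxy)phenyl]-3-hydroxy-4-oxo-3,4-dihydro-2H-chromen-6-yl]methylidene}-3-oxocyclohexa-1,5-dien-1-yl benzoate, the ortho-quinone methide (not isolated) | O=C1C=C(OC(=O)c2ccccc2)C=C/C1=C\c1cc2c(cc1OCc1ccccc1)O[C@H](c1ccc(OCc3ccccc3)c(OCc3ccccc3)c1)[C@@H](O)C2=O | intermediate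
17 | (2R,3S,4S)-3-acetoxy-2-[3,4-bis(benzyloxy)phenyl]-4-[(2R,3R)-7-(benzyloxy)-2-[3,4-bis(benzyloxy)phenyl]-3-hydroxy-4-oxo-3,4-dihydro-2H-chromen-6-yl]-3,4-dihydro-2H-chromen-7-yl benzoate; upper ring all-trans in the spatial sense of the target (C4 reads S only because of the CIP ranking of the benzyl ethers) | O=C(c1ccccc1)Oc1ccc2c(c1)O[C@H](c1ccc(OCc3ccccc3)c(OCc3ccccc3)c1)[C@@H](OC(C)=O)[C@@H]2c1cc2c(cc1OCc1ccccc1)O[C@H](c1ccc(OCc3ccccc3)c(OCc3ccccc3)c1)[C@@H](O)C2=O | intermediate
18 | (2R,3R)-7-(benzyloxy)-2-[3,4-bis(benzyloxy)phenyl]-6-[(2R,3S,4S)-2-[3,4-bis(benzyloxy)phenyl]-3,7-dihydroxy-3,4-dihydro-2H-chromen-4-yl]-3-hydroxy-2,3-dihydro-4H-chromen-4-one | Oc1ccc2c(c1)O[C@H](c1ccc(OCc3ccccc3)c(OCc3ccccc3)c1)[C@@H](O)[C@@H]2c1cc2c(cc1OCc1ccccc1)O[C@H](c1ccc(OCc3ccccc3)c(OCc3ccccc3)c1)[C@@H](O)C2=O | intermediate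
19 | (2R,3R)-2-(3,4-dihydroxyphenyl)-6-[(2R,3S,4R)-2-(3,4-dihydroxyphenyl)-3,7-dihydroxy-3,4-dihydro-2H-chromen-4-yl]-3,7-dihydroxy-2,3-dihydro-4H-chromen-4-one | Oc1ccc2c(c1)O[C@H](c1ccc(O)c(O)c1)[C@@H](O)[C@@H]2c1cc2c(cc1O)O[C@H](c1ccc(O)c(O)c1)[C@@H](O)C2=O | intermediate
20 | CNP0280090.3, (2R,3S,4R)-2-(3,4-dihydroxyphenyl)-6-[(2R,3S,4R)-2-(3,4-dihydroxyphenyl)-3,7-dihydroxy-3,4-dihydro-2H-chromen-4-yl]-3,4-dihydro-2H-chromene-3,4,7-triol | Oc1ccc2c(c1)O[C@H](c1ccc(O)c(O)c1)[C@@H](O)[C@@H]2c1cc2c(cc1O)O[C@H](c1ccc(O)c(O)c1)[C@@H](O)[C@@H]2O | target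

**Step count.** Total: 14 steps. Longest linear sequence: 11 steps (steps 1–7, then 11–14); the dienophile branch (steps 8–10) joins at step 11.

**Steps most likely to fail**

1. Step 11 (the step that carries the label). What may go wrong: slow cycloaddition of the inductively deactivated enol acetate, so that Friedel–Crafts self-alkylation by the quinone methide takes over; incomplete facial control by the catalyst; erosion of the aryl-endo preference. The fallback uses known chemistry, sets out from 12 and 14 and comes back at 18. Compound 14 is converted with TMSCl in EtOH into diethyl (E)-{2-[3,4-bis(benzyloxy)phenyl]ethenyl}boronate F1. Under catalysis by 3,3′-dibromo-1,1′-bi-2-naphthol (enantiomer chosen for the C4 configuration; toluene, 4 Å MS, rt), F1 transfers its alkenyl group to the quinone methide formed from 12, a biphenol-catalysed asymmetric conjugate alkenylation of ortho-quinone methides. This should give the (E)-1,3-diarylallyl phenol F2 with C4 set by the catalyst. TBSCl and imidazole give the aryl silyl ether F3. Shi epoxidation with the enantiomer of the fructose-derived ketone (Oxone, K2CO3 buffer, MeCN/dimethoxymethane, 0 °C) should give the trans (S,S)-epoxide F4 under reagent control. TBAF/AcOH followed by catalytic CSA lets the freed phenol open the epoxide 6-endo at the benzylic carbon with inversion; this closes ring C, still as the last ring, and gives the all-trans 7-O-benzoate F5. K2CO3 in MeOH then gives 18.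

2. Step 7. What may go wrong: acyl transfer between magnesium phenoxides, attack at the carbon between the two ring oxygens, or a second arylation of the product through its own quinone methide. The fallback sets out from 9 and 10 and comes back at 12. Condensation of 9 and 10 with phenylboronic acid (catalytic propionic acid, toluene, reflux with removal of water) ties phenol and aldehyde together under non-basic conditions as the 2-phenyl-4H-1,3,2-benzodioxaborin F6, with ortho regiochemistry enforced by the boron template. Exchange of boron with propane-1,3-diol at rt then frees 12.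

3. Step 6. What may go wrong: reductive loss of bromine, or heat- and amine-induced degradation of the α-ketol during the carbonylation. The fallback sets out from 8 and comes back at 9. Stille coupling of 8 with tributyl(vinyl)stannane (Pd(PPh3)4, toluene, 90 °C, no base) gives the 6-vinyl dihydroflavonol F7. Lemieux–Johnson cleavage (OsO4 cat., NaIO4, 2,6-lutidine, dioxane/H2O) then gives 9.

**Further compounds**

F1 | step 11 | diethyl (E)-{2-[3,4-bis(benzyloxy)phenyl]ethenyl}boronate | CCOB(OCC)/C=C/c1ccc(OCc2ccccc2)c(OCc2ccccc2)c1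
F2 | step 11 | 4-{(E)-1-[(2R,3R)-7-(benzyloxy)-2-[3,4-bis(benzyloxy)phenyl]-3-hydroxy-4-oxo-3,4-dihydro-2H-chromen-6-yl]-3-[3,4-bis(benzyloxy)phenyl]prop-2-en-1-yl}-3-hydroxyphenyl benzoate, C1 of the allyl unit configured as C4 of the target | O=C(c1ccccc1)Oc1ccc(c(O)c1)[C@H](/C=C/c1ccc(OCc2ccccc2)c(OCc2ccccc2)c1)c1cc2c(cc1OCc1ccccc1)O[C@H](c1ccc(OCc3ccccc3)c(OCc3ccccc3)c1)[C@@H](O)C2=O
F3 | step 11 | tert-butyldimethylsilyl ether of the phenol of F2 | O=C(c1ccccc1)Oc1ccc(c(O[Si](C)(C)C(C)(C)C)c1)[C@H](/C=C/c1ccc(OCc2ccccc2)c(OCc2ccccc2)c1)c1cc2c(cc1OCc1ccccc1)O[C@H](c1ccc(OCc3ccccc3)c(OCc3ccccc3)c1)[C@@H](O)C2=O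
F4 | step 11 | trans (S,S)-epoxide of F3 | O=C(c1ccccc1)Oc1ccc(c(O[Si](C)(C)C(C)(C)C)c1)[C@H]([C@@H]1O[C@H]1c1ccc(OCc2ccccc2)c(OCc2ccccc2)c1)c1cc2c(cc1OCc1ccccc1)O[C@H](c1ccc(OCc3ccccc3)c(OCc3ccccc3)c1)[C@@H](O)C2=O
F5 | step 11 | 7-O-benzoate of 18 (upper ring all-trans, 3-OH free) | O=C(c1ccccc1)Oc1ccc2c(c1)O[C@H](c1ccc(OCc3ccccc3)c(OCc3ccccc3)c1)[C@@H](O)[C@@H]2c1cc2c(cc1OCc1ccccc1)O[C@H](c1ccc(OCc3ccccc3)c(OCc3ccccc3)c1)[C@@H](O)C2=O
F6 | step 7 | 4-[(2R,3R)-7-(benzyloxy)-2-[3,4-bis(benzyloxy)phenyl]-3-hydroxy-4-oxo-3,4-dihydro-2H-chromen-6-yl]-2-phenyl-4H-1,3,2-benzodioxaborin-7-yl benzoate (both C4 epimers) | O=C(c1ccccc1)Oc1ccc2c(c1)OB(c1ccccc1)OC2c1cc2c(cc1OCc1ccccc1)O[C@H](c1ccc(OCc3ccccc3)c(OCc3ccccc3)c1)[C@@H](O)C2=O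
F7 | step 6 | (2R,3R)-7-(benzyloxy)-2-[3,4-bis(benzyloxy)phenyl]-6-ethenyl-3-hydroxy-2,3-dihydro-4H-chromen-4-one | C=Cc1cc2c(cc1OCc1ccccc1)O[C@H](c1ccc(OCc3ccccc3)c(OCc3ccccc3)c1)[C@@H](O)C2=O
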